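**Retrosynthetic overview**
1. The C14 hydroperoxide comes last, by SN2 inversion of the (14R)-allylic mesylate of butenolide alcohol 22, followed by global desilylation.
2. The butenolide ring O1–C19(=O)–C18H=C17(CH3)–C16H is the retron of an allenoate. Its O1–C16 bond and C17 methyl are isomeric with the O–CH3 of a methyl 2,3-dienoate C16=C17=C18–C19O2CH3, so 22 comes from (aS)-allenoate 21 by a Pd/MeI methyl-transfer cycloisomerisation.
3. Allenoate 21 comes from propargylic carbonate 20 (anti SN2′ carbonylation). 20 comes from a Nozaki–Hiyama–Kishi union of enol triflate 12 (C1–C13, C21–C25) with aldehyde 19 (C14–C18).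
4. Decalin 12 comes from (+)-larixyl acetate: side-chain cleavage, C8 hydration, and 6α-OH-directed oxidation of the peri 4α-methyl (C23) through a temporary C4–C5–C6–O–C23 ether/lactone ring.
5. Ring order: rings A and B from the chiral pool; temporary tetrahydrofuran/γ-lactone ring (steps 5–6, opened in step 7); butenolide ring last (step 16).

Key step: step 16

Remark on numbering (used for every compound): C1–C10 decalin; chain C11–C19 (C19 = lactone carbonyl, O1 = ring oxygen); C20 = methyl on C17; C21 = methyl on C8; C22 = methyl on C10; C23 = 4α carbon (ester); C24 = 4β methyl; C25 = methylene on C13. In larixyl acetate C21 is the exocyclic methylene, C23/C24 the gem-dimethyl pair and C25 the C13 methyl.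

**Step 1**
Reactants: 1 (+)-larixyl acetate
Product: 2 6α-acetoxy-8(21)-ene C13 methyl ketone
Conditions: KMnO4, BnEt3NCl (cat.), CH2Cl2/H2O, 0 °C → rt
Reagents that add atoms: none
Why: Permanganate should hydroxylate the unhindered monosubstituted C14=C15 vinyl group faster than the shielded exocyclic C8=C21 alkene and cleave the oxidised chain down to the C13 ketone (oxidative degradation of a tertiary vinyl carbinol), with no ring stereocentre touched.

**Step 2**
Reactants: 2 6α-acetoxy-8(21)-ene C13 methyl ketone
Product: 3 6α-acetoxy-8α-hydroxy methyl ketone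
Conditions: Co(acac)2 (20 mol %), PhSiH3, O2 (1 atm), THF/i-PrOH, rt
Reagents that add atoms: oxygen, O=O
Why: Mukaiyama hydration: hydrogen-atom transfer to C21 gives the tertiary C8 radical, which should be trapped by O2 on the α face, away from the axial C22 methyl, to give 8α-OH/8β-CH3 after reduction of the peroxide by the silane; ketone and acetate are inert.

**Step 3**
Reactants: 3 6α-acetoxy-8α-hydroxy methyl ketone
Product: 4 6α-acetoxy-8α-(triethylsilyloxy) methyl ketone
Conditions: TESOTf, 2,6-lutidine, CH2Cl2, −78 → 0 °C; dilute aqueous acid work-up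
Reagents that add atoms: triethylsilyl triflate, CC[Si](CC)(CC)OS(=O)(=O)C(F)(F)F
Why: Silyl triflate silylation of the tertiary alcohol (any enol silane of the ketone is cleaved on work-up), so that later only O6 can form a hypoiodite and O8 cannot add to the C13 ketone.

**Step 4**
Reactants: 4 6α-acetoxy-8α-(triethylsilyloxy) methyl ketone
Product: 5 6α-hydroxy-8α-(triethylsilyloxy) methyl ketone
Conditions: K2CO3, MeOH, 40 °C
Reagents that add atoms: none
Why: Base-catalysed transesterification removes the acetate; the hindered tertiary silyl ether and the ketone should survive.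

**Step 5**
Reactants: 5 6α-hydroxy-8α-(triethylsilyloxy) methyl ketone
Product: 6 6α,23-epoxy (tetrahydrofuran) ether
Conditions: PhI(OAc)2, I2, cyclohexane, hν (visible), 40 °C
Reagents that add atoms: none
Why: Suárez hypoiodite reaction: the O6 alkoxyl radical should abstract hydrogen from the peri, likewise equatorial 4α-methyl C23 through a six-membered transition state (the axial C24, C22 and C21 methyls are out of reach), and O6 then closes onto the C23 iodide, which makes C4 stereogenic with C23 α and C24 β.

**Step 6**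
Reactants: 6 6α,23-epoxy (tetrahydrofuran) ether
Product: 7 23,6α-lactone
Conditions: RuCl3 hydrate (5 mol %), NaIO4, CCl4/MeCN/H2O, rt
Reagents that add atoms: sodium periodate, [Na+].[O-]I(=O)(=O)=O
Why: RuO4 oxidation of a cyclic ether to the lactone at the α-methylene C23; the alternative α-hydrogen at C6 is axial and flanked by the axial C22 and C24 methyls.

**Step 7**
Reactants: 7 23,6α-lactone
Product: 9 methyl 6α-hydroxy-23-oate methyl ketone, via lithium carboxylate 8 (not isolated)
Conditions: LiOH (1.05 equiv), THF/H2O, 60 °C; evaporate; then MeI, NaHCO3, DMF, rt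
Reagents that add atoms: lithium hydroxide, [Li+].[OH-]; iodomethane, CI
Why: Irreversible saponification opens the strained peri-fused γ-lactone and carboxylate O-alkylation fixes the open form as the methyl ester without acidification, so that relactonisation is avoided.

**Step 8**
Reactants: 9 methyl 6α-hydroxy-23-oate methyl ketone
Product: 10 6α,8α-bis(triethylsilyloxy) methyl ester methyl ketone
Conditions: TESOTf, 2,6-lutidine, CH2Cl2, −78 → 0 °C; dilute aqueous acid work-up
Reagents that add atoms: triethylsilyl triflate, CC[Si](CC)(CC)OS(=O)(=O)C(F)(F)F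
Why: Silyl triflate silylation of the hindered equatorial 6α-OH, which blocks attack of O6 on the C23 ester in the basic and electrophilic steps that follow.

**Step 9**
Reactants: 10 6α,8α-bis(triethylsilyloxy) methyl ester methyl ketone
Product: 12 enol triflate C13(OTf)=C25H2, via lithium enolate 11 (not isolated)
Conditions: LDA, THF, −78 °C; then PhNTf2, −78 → 0 °C
Reagents that add atoms: N-phenylbis(trifluoromethanesulfonimide), O=S(=O)(N(c1ccccc1)S(=O)(=O)C(F)(F)F)C(F)(F)F
Why: Kinetic deprotonation of the methyl ketone on the methyl side (C25) and O-triflation give the 2-triflyloxy-1-alkene; the C23 ester has no α-hydrogen and is neopentylic.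

**Step 10**
Reactants: 13 3-(trimethylsilyl)prop-2-ynal; 14 allyltributylstannane
Product: 15 (3R)-1-(trimethylsilyl)hex-5-en-1-yn-3-ol
Conditions: (R)-BINOL (20 mol %), Ti(OiPr)4 (10 mol %), 4 Å MS, CH2Cl2, −20 °C; aqueous NaHCO3 work-up (the BINOL antipode is the one that gives the 3R carbinol)
Reagents that add atoms: none
Why: Keck asymmetric allylation of an ynal; the BINOL–titanium complex selects the aldehyde face and sets the carbinol centre that becomes C16.

**Step 11**
Reactants: 15 (3R)-1-(trimethylsilyl)hex-5-en-1-yn-3-ol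
Product: 16 (3R)-hex-5-en-1-yn-3-ol
Conditions: K2CO3, MeOH, 0 °C
Reagents that add atoms: none
Why: Methanolysis of the C(sp)–Si bond frees the terminal alkyne needed for the hydrogen at C18; the carbinol centre is not affected.

**Step 12**
Reactants: 16 (3R)-hex-5-en-1-yn-3-ol
Product: 17 (3R)-hex-5-en-1-yn-3-yl methyl carbonate
Conditions: ClCO2Me, pyridine, DMAP (cat.), CH2Cl2, 0 °C
Reagents that add atoms: methyl chloroformate, COC(=O)Cl
Why: O-acylation with retention installs the propargylic leaving group that is used in step 15.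

**Step 13**
Reactants: 17 (3R)-hex-5-en-1-yn-3-yl methyl carbonate
Product: 19 (3R)-3-[(methoxycarbonyl)oxy]pent-4-ynal, via ozonide 18 (not isolated)
Conditions: O3 (dosed to about 1 equiv), CH2Cl2, −78 °C; then Me2S, −78 °C → rt; used crude
Reagents that add atoms: ozone, [O-][O+]=O
Why: Ozonolysis with reductive work-up; the alkene reacts far faster than the terminal alkyne, and the neutral work-up avoids β-elimination of the carbonate.

**Step 14**
Reactants: 12 enol triflate C13(OTf)=C25H2; 19 (3R)-3-[(methoxycarbonyl)oxy]pent-4-ynal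
Product: 20 (14R,16R)-14-hydroxy-16-(methoxycarbonyloxy)-13(25)-en-17-yne
Conditions: CrCl2 (3 equiv), chiral N-[2-(4-isopropyl-4,5-dihydrooxazol-2-yl)-6-methylphenyl]methanesulfonamide (3.3 equiv, antipode that gives 14R), Et3N, NiCl2 (5 mol %), THF, rt
Reagents that add atoms: none
Why: Nozaki–Hiyama–Kishi coupling: nickel-catalysed activation of the alkenyl triflate, transmetalation to chromium and addition to the aldehyde, the chiral sulfonamide–chromium complex selecting the face that gives (14R); ester, carbonate, terminal alkyne and silyl ethers are tolerated by the organochromium reagent.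

**Step 15**
Reactants: 20 (14R,16R)-14-hydroxy-16-(methoxycarbonyloxy)-13(25)-en-17-yne
Product: 21 methyl (14R,aS)-14-hydroxy-16,17-dienoate (allenoate)
Conditions: Pd2(dba)3·CHCl3 (2.5 mol %), PPh3 (10 mol %), CO (10 bar), MeOH/THF, 25 °C
Reagents that add atoms: carbon monoxide, [C-]#[O+]; methanol, CO
Why: Palladium-catalysed carbonylation of a propargylic carbonate: anti SN2′ oxidative addition with loss of CO2 gives the allenylpalladium species, and CO insertion with methanolysis gives the 2,3-dienoate, so the (16R) centre is transcribed into the (aS) axis; the free C14 hydroxyl and the 1,1-disubstituted alkene are inert under these neutral conditions.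

**Step 16**
Reactants: 21 methyl (14R,aS)-14-hydroxy-16,17-dienoate (allenoate)
Product: 22 (14R,16S)-14-hydroxy butenolide
Conditions: Pd(CH3)I(PPh3)2 (5 mol %), MeI (10 mol %), MeCN, 50 °C
Reagents that add atoms: none
Why: Proposed new method: Pd(CH3)I(PPh3)2 should coordinate the distal C16=C17 bond of the allenoate on the face remote from the ester, the ester carbonyl oxygen then adds to C16 anti to palladium to give a 2-methoxyfuranylium ion carrying a vinyl(methyl)palladium unit at C17, C(sp2)–CH3 reductive elimination places the C20 methyl on C17 and releases zerovalent palladium, and iodide demethylates the oxocarbenium ion to the butenolide and MeI, which re-enters by oxidative addition, so that the ester methyl is relayed from oxygen to carbon in a net isomerisation. The closest known reaction types are the zerovalent-palladium-catalysed coupling–cyclisation of 2,3-allenoic acids with aryl halides (β-aryl butenolides with axial-to-central chirality transfer) and the electrophile-induced cyclisation of alkyl 2,3-allenoates in which the O-alkyl group leaves as alkyl halide (I2, or PdCl2 with allyl bromide). The butenolide ring is closed in a 5-endo mode onto the allene, which is geometrically easy because the C16=C17 π bond lies in the plane of the C18 substituents and so points at the carbonyl oxygen. The new C16 stereocentre is controlled by the (aS) axis alone: the tethered oxygen can reach C16 only from the side on which the ester sits, which gives (16S), the net inversion of the C16 carbonate centre of 20. The step needs methyl delivery to the central carbon C17 and not to C16 or C18, which follows from the oxypalladation/reductive elimination sequence, and it needs the axis to survive, which the absence of base and of free phosphine should secure; the free C14 hydroxyl could reach C16 only through an oxetane and is not expected to compete.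

**Step 17**
Reactants: 22 (14R,16S)-14-hydroxy butenolide
Product: 24 (14S,16S)-14-hydroperoxide 6α,8α-bis(triethylsilyl) ether, via allylic mesylate 23 (not isolated)
Conditions: MsCl, Et3N, CH2Cl2, −60 °C; then anhydrous H2O2 in Et2O (excess), −60 → 0 °C; pH 7 buffer work-up
Reagents that add atoms: methanesulfonyl chloride, CS(=O)(=O)Cl (atoms present only in 23); hydrogen peroxide, OO
Why: Displacement of a secondary methanesulfonate by hydrogen peroxide (the classical route to secondary alkyl hydroperoxides): the allylic mesylate is made and displaced in one flask at low temperature, the SN2 path inverting C14 from R to S; O6 and O8 are silylated and the butenolide is not attacked by neutral H2O2.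

**Step 18**
Reactants: 24 (14S,16S)-14-hydroperoxide 6α,8α-bis(triethylsilyl) ether
Product: 25 target compound
Conditions: HF·pyridine, pyridine/THF, 0 °C → rt
Reagents that add atoms: none
Why: Fluoride cleavage of both triethylsilyl ethers under buffered, non-basic conditions that should leave the hydroperoxide (no Kornblum–DeLaMare elimination), the butenolide and the hydroxy methyl ester (no 6,23-lactonisation) intact.

**Compound list**
1 | (+)-larixyl acetate, (13S)-6α-acetoxylabda-8(17),14-dien-13-ol | C=C[C@@](C)(O)CC[C@@H]1[C@@]2(C)CCCC(C)(C)[C@@H]2[C@@H](OC(C)=O)CC1=C | starting material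
2 | 6α-acetoxy-8(21)-ene C13 methyl ketone (5α-H, 10β-CH3 trans-decalin, 9β-CH2CH2COCH3) | CC(=O)CC[C@@H]1[C@@]2(C)CCCC(C)(C)[C@@H]2[C@@H](OC(C)=O)CC1=C | intermediate
3 | 6α-acetoxy-8α-hydroxy-8β-methyl methyl ketone | CC(=O)CC[C@@H]1[C@@]2(C)CCCC(C)(C)[C@@H]2[C@@H](OC(C)=O)C[C@@]1(C)O | intermediate
4 | 6α-acetoxy-8α-(triethylsilyloxy) methyl ketone | CC(=O)CC[C@@H]1[C@@]2(C)CCCC(C)(C)[C@@H]2[C@@H](OC(C)=O)C[C@@]1(C)O[Si](CC)(CC)CC | intermediate
5 | 6α-hydroxy-8α-(triethylsilyloxy) methyl ketone | CC(=O)CC[C@@H]1[C@@]2(C)CCCC(C)(C)[C@@H]2[C@@H](O)C[C@@]1(C)O[Si](CC)(CC)CC | intermediate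
6 | 6α,23-epoxy ether (O6 bonded to the 4α-CH2; 4β-CH3; 8α-OTES; methyl ketone) | CC(=O)CC[C@@H]1[C@@]2(C)CCC[C@@](C)(CO3)[C@@H]2[C@@H]3C[C@@]1(C)O[Si](CC)(CC)CC | intermediate
7 | 23,6α-lactone (C23=O; 4β-CH3; 8α-OTES; methyl ketone) | CC(=O)CC[C@@H]1[C@@]2(C)CCC[C@@](C)(C(=O)O3)[C@@H]2[C@@H]3C[C@@]1(C)O[Si](CC)(CC)CC | intermediate
8 | lithium 6α-hydroxy-8α-(triethylsilyloxy)-23-carboxylate | CC(=O)CC[C@@H]1[C@@]2(C)CCC[C@@](C)(C(=O)[O-])[C@@H]2[C@@H](O)C[C@@]1(C)O[Si](CC)(CC)CC.[Li+] | intermediate
9 | methyl 6α-hydroxy-8α-(triethylsilyloxy)-23-oate methyl ketone (4α-CO2CH3, 4β-CH3) | CC(=O)CC[C@@H]1[C@@]2(C)CCC[C@@](C)(C(=O)OC)[C@@H]2[C@@H](O)C[C@@]1(C)O[Si](CC)(CC)CC | intermediate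
10 | 6α,8α-bis(triethylsilyloxy) methyl ester methyl ketone | CC(=O)CC[C@@H]1[C@@]2(C)CCC[C@@](C)(C(=O)OC)[C@@H]2[C@@H](O[Si](CC)(CC)CC)C[C@@]1(C)O[Si](CC)(CC)CC | intermediate
11 | lithium enolate of 10 (C13=C25) | C=C([O-])CC[C@@H]1[C@@]2(C)CCC[C@@](C)(C(=O)OC)[C@@H]2[C@@H](O[Si](CC)(CC)CC)C[C@@]1(C)O[Si](CC)(CC)CC.[Li+] | intermediate
12 | enol triflate C13(OTf)=C25H2 | C=C(OS(=O)(=O)C(F)(F)F)CC[C@@H]1[C@@]2(C)CCC[C@@](C)(C(=O)OC)[C@@H]2[C@@H](O[Si](CC)(CC)CC)C[C@@]1(C)O[Si](CC)(CC)CC | intermediate
13 | 3-(trimethylsilyl)prop-2-ynal | C[Si](C)(C)C#CC=O | starting material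
14 | allyltributylstannane | C=CC[Sn](CCCC)(CCCC)CCCC | starting material
15 | (3R)-1-(trimethylsilyl)hex-5-en-1-yn-3-ol | C=CC[C@@H](O)C#C[Si](C)(C)C | intermediate
16 | (3R)-hex-5-en-1-yn-3-ol | C=CC[C@@H](O)C#C | intermediate
17 | (3R)-hex-5-en-1-yn-3-yl methyl carbonate | C=CC[C@@H](OC(=O)OC)C#C | intermediate
18 | ozonide (1,2,4-trioxolane) of 17, epimeric at the trioxolane carbon | C1(C[C@@H](OC(=O)OC)C#C)OCOO1 | intermediate
19 | (3R)-3-[(methoxycarbonyl)oxy]pent-4-ynal | O=CC[C@@H](OC(=O)OC)C#C | intermediate
20 | (14R,16R)-14-hydroxy-16-(methoxycarbonyloxy)-13(25)-en-17-yne, 6α,8α-bis-TES, methyl 23-ester | C=C(CC[C@@H]1[C@@]2(C)CCC[C@@](C)(C(=O)OC)[C@@H]2[C@@H](O[Si](CC)(CC)CC)C[C@@]1(C)O[Si](CC)(CC)CC)[C@@H](C[C@@H](OC(=O)OC)C#C)O | intermediate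
21 | methyl (14R,aS)-14-hydroxy-13(25)-ene-16,17-dienoate (C16=C17=C18–C19O2CH3; P helicity), 6α,8α-bis-TES | C=C(CC[C@@H]1[C@@]2(C)CCC[C@@](C)(C(=O)OC)[C@@H]2[C@@H](O[Si](CC)(CC)CC)C[C@@]1(C)O[Si](CC)(CC)CC)[C@@H](CC([H])=[C@@]=C([H])C(=O)OC)O | intermediate
22 | (14R,16S)-14-hydroxy butenolide (4-methyl-2(5H)-furanone at C16), 6α,8α-bis-TES | C=C(CC[C@@H]1[C@@]2(C)CCC[C@@](C)(C(=O)OC)[C@@H]2[C@@H](O[Si](CC)(CC)CC)C[C@@]1(C)O[Si](CC)(CC)CC)[C@@H](C[C@@H]1OC(=O)C=C1C)O | intermediate
23 | (14R,16S)-14-methanesulfonate of 22 | C=C(CC[C@@H]1[C@@]2(C)CCC[C@@](C)(C(=O)OC)[C@@H]2[C@@H](O[Si](CC)(CC)CC)C[C@@]1(C)O[Si](CC)(CC)CC)[C@@H](C[C@@H]1OC(=O)C=C1C)OS(C)(=O)=O | intermediate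
24 | (14S,16S)-14-hydroperoxide, 6α,8α-bis(triethylsilyl) ether | C=C(CC[C@@H]1[C@@]2(C)CCC[C@@](C)(C(=O)OC)[C@@H]2[C@@H](O[Si](CC)(CC)CC)C[C@@]1(C)O[Si](CC)(CC)CC)[C@H](C[C@@H]1OC(=O)C=C1C)OO | intermediate
25 | target: methyl (14S,16S)-14-hydroperoxy-6α,8α-dihydroxy-13(25)-en-19,16-olide-23-oate | C=C(CC[C@@H]1[C@@]2(C)CCC[C@@](C)(C(=O)OC)[C@@H]2[C@@H](O)C[C@@]1(C)O)[C@H](C[C@@H]1OC(=O)C=C1C)OO | target

**Step count and risks**
Total steps: 18. Longest linear sequence: 14 steps (steps 1–9 and 14–18, from 1 to 25).

Steps most likely to fail: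

1. Step 16 (proposed new method). The methyl-relay cycle may stall if the methylpalladium iodide does not activate the allene. The vinylpalladium intermediate may be protonated instead of methylated. Reversible π-allyl formation may erode the allene axis before the C–O bond forms. Fallback from 21: iodolactonisation (I2, MeCN/H2O, rt) is a known anti electrophilic cyclisation of alkyl 2,3-allenoates with the same axial-to-central transfer and loss of the ester methyl as MeI; it gives the β-iodobutenolide F1. Stille methylation of this vinyl iodide (Me4Sn, Pd2(dba)3, AsPh3, CuI, NMP, 50 °C) then gives 22, where the route is rejoined.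

2. Step 17. Hydrogen peroxide may attack C25 in an SN2′ sense, the allylic mesylate may ionise with loss of configuration at C14 or eliminate to the diene, and amine base may trigger Kornblum–DeLaMare dehydration of the product. Fallback from 22: reductive 1,3-transposition of the allylic alcohol through its allylic diazene (2-nitrobenzenesulfonylhydrazide, PPh3, DEAD, THF, −30 °C → rt) gives the (13E)-trisubstituted alkene F2. A Schenck ene reaction (O2, tetraphenylporphyrin, hν, CH2Cl2, 0 °C) then adds oxygen at C14 with hydrogen abstraction from the C25 methyl and gives 24, where the route is rejoined. This fallback gives up control at C14, so 24 would have to be separated from its C14 epimer and from the C13 tertiary hydroperoxide.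

3. Step 5. The iodine/PhI(OAc)2 system may iodinate α to the ketone, the acid set free may remove the tertiary silyl ether and open radical chemistry at O8, and closure of the neopentylic C23 iodide may be slow. Fallback from 5: nitrosation (NOCl, pyridine, −20 °C) gives the nitrite ester F3. Barton nitrite photolysis (hν, toluene, 0 °C; then warming to tautomerise the nitroso compound) gives the C23 aldoxime F4 without iodine or an oxidant. Transoximation (aqueous CH2O, PPTS, THF) gives the 6α-hydroxy C23 aldehyde F5, which is in equilibrium with its lactol. Fétizon oxidation (Ag2CO3 on Celite, benzene, reflux) gives lactone 7, where the route is rejoined.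

**Further compounds**
F1 | step 16 | (14R,16S)-14-hydroxy β-iodobutenolide (4-iodo-2(5H)-furanone at C16), 6α,8α-bis-TES | C=C(CC[C@@H]1[C@@]2(C)CCC[C@@](C)(C(=O)OC)[C@@H]2[C@@H](O[Si](CC)(CC)CC)C[C@@]1(C)O[Si](CC)(CC)CC)[C@@H](C[C@@H]1OC(=O)C=C1I)O
F2 | step 17 | (13E,16S)-13(14)-ene butenolide (C25 as methyl on C13), 6α,8α-bis-TES | C\C(CC[C@@H]1[C@@]2(C)CCC[C@@](C)(C(=O)OC)[C@@H]2[C@@H](O[Si](CC)(CC)CC)C[C@@]1(C)O[Si](CC)(CC)CC)=C/C[C@@H]1OC(=O)C=C1C
F3 | step 5 | 6α-nitrite ester of 5 | CC(=O)CC[C@@H]1[C@@]2(C)CCCC(C)(C)[C@@H]2[C@@H](ON=O)C[C@@]1(C)O[Si](CC)(CC)CC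
F4 | step 5 | 6α-hydroxy C23 (E)-aldoxime | CC(=O)CC[C@@H]1[C@@]2(C)CCC[C@@](C)(/C=N/O)[C@@H]2[C@@H](O)C[C@@]1(C)O[Si](CC)(CC)CC
F5 | step 5 | 6α-hydroxy C23 aldehyde (open form of the lactol) | CC(=O)CC[C@@H]1[C@@]2(C)CCC[C@@](C)(C=O)[C@@H]2[C@@H](O)C[C@@]1(C)O[Si](CC)(CC)CC
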